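**Retrosynthetic overview**

- The strategy rests on ring C (O1–C2–C3–C4–C4a–C8a): the C3 hydroxyl and the C4 carbonyl are vicinal oxygens, i.e. an oxidised C3=C4 alkene whose two faces are told apart by the aryl group on C2.
- Target 17 ⇐ hexabenzyl ether 16 ⇐ C4 carbinol 15 (O3 benzylated) ⇐ 2,3-trans-3,4-cis-diol 13 ⇐ osmium dihydroxylation of the (2S)-flav-3-ene 11 (C3–O and C4–O).
- Flavene 11 ⇐ (2S)-flavanone 8 (reduction, dehydration) ⇐ chromone 6 + arylboronic acid 7 by asymmetric conjugate arylation, which sets C2.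
- Chromone 6 ⇐ 2-hydroxyacetophenone 4 ⇐ phloroacetophenone 1, whose acetyl group blocks one ring carbon so that C-benzylation at the other two is exhaustive and later supplies C3 and C4.
- Ring order: ring A is bought; ring C is closed in step 3 (O1–C2 bond); ring B is attached at C2 in step 4; no ring is closed afterwards.

Key step: step 7

Remark: C2 keeps one spatial arrangement from step 4 on. Its descriptor is S in 8, 9 and 11 and R from 13 on only because an oxygen on C3 raises C3 above the aryl group in the CIP ranking.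

Assumption: in step 4 the (S)-diphosphine is taken to give the 2S product, by analogy with (S)-biaryl diphosphine–rhodium additions to cyclic enones (same enone face). If the sense is the opposite, the antipodal ligand is used.

**Route**

Step 1
Reactants: 1 2',4',6'-trihydroxyacetophenone (phloroacetophenone); 2 4-(benzyloxy)benzyl alcohol (2.3 equiv)
Product: 3 3',5'-bis[4-(benzyloxy)benzyl]-2',4',6'-trihydroxyacetophenone
Conditions: Sc(OTf)3 (10 mol%), MeCN, 50 °C, slow addition of 2
Reagents that add atoms: none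
Why: Lewis-acid ionisation of the p-alkoxybenzylic alcohol gives a stabilised benzylic cation that undergoes Friedel–Crafts alkylation at the only two free, strongly activated ring carbons (C3', C5') of the acylphloroglucinol, the acetyl group blocking the third carbon so that no statistical control is needed.

Step 2
Reactants: 3 3',5'-bis[4-(benzyloxy)benzyl]-2',4',6'-trihydroxyacetophenone
Product: 4 1-{4,6-bis(benzyloxy)-3,5-bis[4-(benzyloxy)benzyl]-2-hydroxyphenyl}ethanone
Conditions: BnBr (2.3 equiv), K2CO3 (3 equiv), DMF, 50 °C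
Reagents that add atoms: benzyl bromide, BrCc1ccccc1
Why: Williamson etherification under weak base alkylates the 4'-OH and one of the two equivalent ortho hydroxyls, while the last ortho OH is held in a strong hydrogen bond to the acetyl carbonyl and stays free for the ring closure; DMF favours O- over C-alkylation.

Step 3
Reactants: 4 1-{4,6-bis(benzyloxy)-3,5-bis[4-(benzyloxy)benzyl]-2-hydroxyphenyl}ethanone
Product: 6 5,7-bis(benzyloxy)-6,8-bis[4-(benzyloxy)benzyl]chromone, via enaminone 5 (not isolated)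
Conditions: DMF-DMA (3 equiv), toluene, 95 °C; then conc. HCl, CH2Cl2, rt
Reagents that add atoms: N,N-dimethylformamide dimethyl acetal, COC(OC)N(C)C
Why: Condensation of the methyl ketone with the formamide acetal gives the enaminone, and acid-promoted conjugate addition of the phenol with loss of dimethylamine closes the pyranone ring (standard enaminone route to chromones), leaving C2 unsubstituted.

Step 4
Reactants: 6 5,7-bis(benzyloxy)-6,8-bis[4-(benzyloxy)benzyl]chromone; 7 4-(benzyloxy)phenylboronic acid (3 equiv)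
Product: 8 (2S)-5,7-bis(benzyloxy)-2-[4-(benzyloxy)phenyl]-6,8-bis[4-(benzyloxy)benzyl]chroman-4-one
Conditions: [Rh(OH)((S)-MeO-F12-BIPHEP)]2 (3 mol% Rh), toluene/H2O (10:1), 50 °C, no added base
Reagents that add atoms: none
Why: Rhodium-catalysed asymmetric 1,4-addition of an arylboronic acid to a chromone (Hayashi–Miyaura type): transmetalation gives an aryl–Rh(I) species whose electron-poor chiral diphosphine selects the enone face for carbometalation and sets C2 as S, and the base-free medium avoids retro-oxa-Michael racemisation of the flavanone.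

Step 5
Reactants: 8 (2S)-5,7-bis(benzyloxy)-2-[4-(benzyloxy)phenyl]-6,8-bis[4-(benzyloxy)benzyl]chroman-4-one
Product: 9 (2S,4S)-5,7-bis(benzyloxy)-2-[4-(benzyloxy)phenyl]-6,8-bis[4-(benzyloxy)benzyl]chroman-4-ol (2,4-cis)
Conditions: NaBH4, THF/MeOH, 0 °C → rt
Reagents that add atoms: none
Why: Borohydride reduction of the aryl ketone by axial hydride attack should give mainly the equatorial 2,4-cis alcohol; the C4 configuration is of no consequence because it is removed in step 6, and C2 is not touched.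

Step 6
Reactants: 9 (2S,4S)-5,7-bis(benzyloxy)-2-[4-(benzyloxy)phenyl]-6,8-bis[4-(benzyloxy)benzyl]chroman-4-ol
Product: 11 (2S)-5,7-bis(benzyloxy)-2-[4-(benzyloxy)phenyl]-6,8-bis[4-(benzyloxy)benzyl]-2H-chromene (penta-O-benzyl flav-3-ene), via sulfamate salt 10 (not isolated)
Conditions: Burgess reagent (2 equiv), THF, rt → 50 °C, argon, dark; Et3N-deactivated silica
Reagents that add atoms: none
Why: Burgess dehydration: the alcohol is converted into its sulfamate ester, which as a 2,4,6-trialkoxybenzylic system loses sulfamate and a C3 proton under neutral conditions to give the conjugated C3=C4 alkene, without the acid that would dimerise or disproportionate the flavene and without involving C2.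

Step 7
Reactants: 11 (2S)-5,7-bis(benzyloxy)-2-[4-(benzyloxy)phenyl]-6,8-bis[4-(benzyloxy)benzyl]-2H-chromene
Product: 13 (2R,3S,4S)-5,7-bis(benzyloxy)-2-[4-(benzyloxy)phenyl]-6,8-bis[4-(benzyloxy)benzyl]chroman-3,4-diol (2,3-trans-3,4-cis), via osmate(VI) ester 12 (not isolated)
Conditions: K2OsO4·2H2O (3 mol%), NMO (1.5 equiv), THF/acetone/H2O (4:4:1), 0 °C → rt, dark; aq. Na2SO3
Reagents that add atoms: N-methylmorpholine N-oxide, C[N+]1([O-])CCOCC1; water, O
Why: OsO4 adds to the C3=C4 π bond in a concerted suprafacial [3+2] cycloaddition to give the cyclic osmate(VI) ester 12, which is hydrolysed in the aqueous medium to the cis-diol while N-methylmorpholine N-oxide returns Os(VI) to Os(VIII). The closest known reaction is the catalytic osmium dihydroxylation of flav-3-enes and other 2H-chromenes, which gives 2,3-trans-3,4-cis-flavan-3,4-diols. No ring of the product is closed (the five-membered osmate ring is transient); the bonds formed are C3–O and C4–O. C3 is set by the C2 aryl group, which shields its own face of the adjacent alkene carbon so that osmium approaches anti to it (3-O trans to the aryl, 3S), and C4 is set by the suprafacial delivery (4-O cis to 3-O, 4S; erased in step 9). The step needs diastereofacial selectivity, secured by the single stereocentre C2 next to C3, and chemoselectivity, secured because C3=C4 is the only non-aromatic C=C and is an electron-rich styrenyl alkene, while benzyl ethers and ArCH2Ar groups are inert to Os(VIII)/NMO. No chiral ligand is added, because face prediction by cinchona ligands is unreliable for cis-disubstituted cyclic alkenes and substrate control already points the right way.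

Step 8
Reactants: 13 (2R,3S,4S)-5,7-bis(benzyloxy)-2-[4-(benzyloxy)phenyl]-6,8-bis[4-(benzyloxy)benzyl]chroman-3,4-diol
Product: 15 (2R,3S,4S)-3,5,7-tris(benzyloxy)-2-[4-(benzyloxy)phenyl]-6,8-bis[4-(benzyloxy)benzyl]chroman-4-ol, via stannylene acetal 14 (not isolated)
Conditions: Bu2SnO (1.1 equiv), toluene, reflux (Dean–Stark); then BnBr (1.3 equiv), CsF (1.5 equiv), DMF, rt
Reagents that add atoms: benzyl bromide, BrCc1ccccc1
Why: Regioselective alkylation of a cis-1,2-diol through its dibutylstannylene acetal: fluoride-activated tin delivers benzyl to the equatorial oxygen O3, the pseudo-axial benzylic O4 being further shielded by the peri 5-benzyloxy group, so the two hydroxyls are differentiated without exposing the free glycol to an oxidant such as MnO2 that would cleave the C3–C4 bond.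

Step 9
Reactants: 15 (2R,3S,4S)-3,5,7-tris(benzyloxy)-2-[4-(benzyloxy)phenyl]-6,8-bis[4-(benzyloxy)benzyl]chroman-4-ol
Product: 16 (2R,3R)-3,5,7-tris(benzyloxy)-2-[4-(benzyloxy)phenyl]-6,8-bis[4-(benzyloxy)benzyl]chroman-4-one (hexa-O-benzylgericudranin D)
Conditions: Dess–Martin periodinane (1.5 equiv), pyridine (3 equiv), CH2Cl2, 0 °C → rt
Reagents that add atoms: none
Why: Dess–Martin oxidation of the now unique secondary benzylic alcohol gives the aryl ketone under buffered conditions that leave C3 (already in the thermodynamically preferred 2,3-trans arrangement), C2 and the diarylmethane CH2 groups untouched.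

Step 10
Reactants: 16 (2R,3R)-3,5,7-tris(benzyloxy)-2-[4-(benzyloxy)phenyl]-6,8-bis[4-(benzyloxy)benzyl]chroman-4-one
Product: 17 gericudranin D, (2R,3R)-3,5,7-trihydroxy-6,8-bis(4-hydroxybenzyl)-2-(4-hydroxyphenyl)chroman-4-one
Conditions: H2 (1 atm), 20% Pd(OH)2/C, THF/MeOH, rt
Reagents that add atoms: none
Why: Catalytic hydrogenolysis cleaves all six benzyl ethers (five aryl, one alkyl) under neutral conditions, at which the C2–O1 bond, the electron-rich C4 aryl ketone and the diarylmethanes are not reduced, and no base is present to epimerise C2 or C3.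

**Compound list**

1 | 2',4',6'-trihydroxyacetophenone | CC(=O)c1c(O)cc(O)cc1O | starting material
2 | 4-(benzyloxy)benzyl alcohol | OCc1ccc(OCc2ccccc2)cc1 | starting material
3 | 3',5'-bis[4-(benzyloxy)benzyl]-2',4',6'-trihydroxyacetophenone | CC(=O)c1c(O)c(Cc2ccc(OCc3ccccc3)cc2)c(O)c(Cc2ccc(OCc3ccccc3)cc2)c1O | intermediate
4 | 1-{4,6-bis(benzyloxy)-3,5-bis[4-(benzyloxy)benzyl]-2-hydroxyphenyl}ethanone | CC(=O)c1c(O)c(Cc2ccc(OCc3ccccc3)cc2)c(OCc2ccccc2)c(Cc2ccc(OCc3ccccc3)cc2)c1OCc1ccccc1 | intermediate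
5 | (E)-enaminone, 3-(dimethylamino)-1-aryl-prop-2-en-1-one derived from 4 | CN(C)/C=C/C(=O)c1c(O)c(Cc2ccc(OCc3ccccc3)cc2)c(OCc2ccccc2)c(Cc2ccc(OCc3ccccc3)cc2)c1OCc1ccccc1 | intermediate
6 | 5,7-bis(benzyloxy)-6,8-bis[4-(benzyloxy)benzyl]chromone | O=c1ccoc2c(Cc3ccc(OCc4ccccc4)cc3)c(OCc3ccccc3)c(Cc3ccc(OCc4ccccc4)cc3)c(OCc3ccccc3)c12 | intermediate
7 | 4-(benzyloxy)phenylboronic acid | OB(O)c1ccc(OCc2ccccc2)cc1 | starting material
8 | (2S)-5,7-bis(benzyloxy)-2-[4-(benzyloxy)phenyl]-6,8-bis[4-(benzyloxy)benzyl]chroman-4-one | O=C1C[C@@H](c2ccc(OCc3ccccc3)cc2)Oc2c(Cc3ccc(OCc4ccccc4)cc3)c(OCc3ccccc3)c(Cc3ccc(OCc4ccccc4)cc3)c(OCc3ccccc3)c12 | intermediate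
9 | (2S,4S)-2,4-cis-chroman-4-ol derived from 8 | O[C@H]1C[C@@H](c2ccc(OCc3ccccc3)cc2)Oc2c(Cc3ccc(OCc4ccccc4)cc3)c(OCc3ccccc3)c(Cc3ccc(OCc4ccccc4)cc3)c(OCc3ccccc3)c12 | intermediate
10 | triethylammonium salt of the C4 O-sulfonyl-N-(methoxycarbonyl)sulfamate of 9 | COC(=O)[N-]S(=O)(=O)O[C@H]1C[C@@H](c2ccc(OCc3ccccc3)cc2)Oc2c(Cc3ccc(OCc4ccccc4)cc3)c(OCc3ccccc3)c(Cc3ccc(OCc4ccccc4)cc3)c(OCc3ccccc3)c12.CC[NH+](CC)CC | intermediate
11 | (2S)-5,7-bis(benzyloxy)-2-[4-(benzyloxy)phenyl]-6,8-bis[4-(benzyloxy)benzyl]-2H-chromene | C1=C[C@@H](c3ccc(OCc4ccccc4)cc3)Oc2c(Cc3ccc(OCc4ccccc4)cc3)c(OCc3ccccc3)c(Cc3ccc(OCc4ccccc4)cc3)c(OCc3ccccc3)c12 | intermediate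
12 | cyclic osmate(VI) ester of diol 13 (O3 and O4 bridged by OsO2, anti to the C2 aryl) | O=[Os]1(=O)O[C@H]2c3c(OCc4ccccc4)c(Cc4ccc(OCc5ccccc5)cc4)c(OCc4ccccc4)c(Cc4ccc(OCc5ccccc5)cc4)c3O[C@H](c3ccc(OCc4ccccc4)cc3)[C@H]2O1 | intermediate
13 | (2R,3S,4S)-penta-O-benzyl 2,3-trans-3,4-cis-flavan-3,4-diol | O[C@H]1c2c(OCc3ccccc3)c(Cc3ccc(OCc4ccccc4)cc3)c(OCc3ccccc3)c(Cc3ccc(OCc4ccccc4)cc3)c2O[C@H](c2ccc(OCc3ccccc3)cc2)[C@H]1O | intermediate
14 | 2,2-dibutyl-1,3,2-dioxastannolane (stannylene acetal) of diol 13 | CCCC[Sn]1(CCCC)O[C@H]2c3c(OCc4ccccc4)c(Cc4ccc(OCc5ccccc5)cc4)c(OCc4ccccc4)c(Cc4ccc(OCc5ccccc5)cc4)c3O[C@H](c3ccc(OCc4ccccc4)cc3)[C@H]2O1 | intermediate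
15 | (2R,3S,4S)-3-O-benzyl ether of 13 (free 4-OH) | O[C@H]1c2c(OCc3ccccc3)c(Cc3ccc(OCc4ccccc4)cc3)c(OCc3ccccc3)c(Cc3ccc(OCc4ccccc4)cc3)c2O[C@H](c2ccc(OCc3ccccc3)cc2)[C@H]1OCc1ccccc1 | intermediate
16 | (2R,3R)-hexa-O-benzylgericudranin D | O=C1c2c(OCc3ccccc3)c(Cc3ccc(OCc4ccccc4)cc3)c(OCc3ccccc3)c(Cc3ccc(OCc4ccccc4)cc3)c2O[C@H](c2ccc(OCc3ccccc3)cc2)[C@H]1OCc1ccccc1 | intermediate
17 | gericudranin D | O=C1c2c(O)c(Cc3ccc(O)cc3)c(O)c(Cc3ccc(O)cc3)c2O[C@H](c2ccc(O)cc2)[C@H]1O | target

**Step count**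

Total step count: 10. Longest linear sequence: 10 steps (1 → 17); 2 and 7 are commercial building blocks.

**Steps most likely to fail**

Step 4. Carbometalation may stall on the electron-rich, 5-alkoxy-substituted enone, or the enantiomeric purity may erode through reversible ring opening of the flavanone. The fallback sets out from 4 and comes back at 9. Claisen–Schmidt condensation of 4 with 4-(benzyloxy)benzaldehyde (KOH, EtOH/THF) should give the 2'-hydroxychalcone F1. Oxa-Michael cyclisation (NaOAc, EtOH, reflux) should give the racemic flavanone F2. Kinetic resolution by Noyori–Ikariya transfer hydrogenation (RuCl(p-cymene)(TsDPEN), HCO2H/Et3N, the antipode that consumes the 2S ketone) should reduce the 2S enantiomer to the cis-flavan-4-ol 9. The unreacted (2R)-flavanone F3 is separated and returned to F2 by base through F1.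

Step 7. Facial discrimination may be insufficient on this fully substituted chromene, or hydrolysis of the hindered osmate ester may be slow enough to allow secondary oxidation. The fallback sets out from 11 and comes back at 15; it forms C3–O by epoxidation and C4–O by solvolysis. Dimethyldioxirane in acetone/MeOH at −40 °C should epoxidise anti to the C2 aryl group to give the 3,4-epoxide F4 (not isolated). Its benzylic C4–O bond should open in situ with methanol to give the 2,3-trans-3-hydroxy-4-methoxyflavan F5 (C4 epimers). Benzylation of the single free hydroxyl (NaH, BnBr, THF/DMF) should give the 3-O-benzyl-4-methoxyflavan F6. Mild aqueous acid (PPTS, THF/H2O) should exchange the benzylic methoxy group for hydroxyl, giving 15 together with its C4 epimer F7; both converge on 16 in step 9.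

Step 8. Benzyl may be delivered to the wrong oxygen, or the benzylic C4–O bond may ionise under the tin/fluoride conditions. The fallback sets out from 13 and comes back at 17; it differentiates the hydroxyls by steric silylation. TBSCl/imidazole in DMF at 0 °C should silylate the less hindered equatorial 3-OH to give the 3-O-TBS diol F8. Dess–Martin oxidation should give the 3-O-TBS ketone F9. HF·pyridine in THF should give the penta-O-benzyl dihydroflavonol F10, and hydrogenolysis under the step 10 conditions should give 17.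

**Further compounds**

F1 | step 4 | 2'-hydroxychalcone from 4 and 4-(benzyloxy)benzaldehyde | O=C(/C=C/c1ccc(OCc2ccccc2)cc1)c1c(O)c(Cc2ccc(OCc3ccccc3)cc2)c(OCc2ccccc2)c(Cc2ccc(OCc3ccccc3)cc2)c1OCc1ccccc1
F2 | step 4 | racemic flavanone (racemate of 8) | O=C1CC(c2ccc(OCc3ccccc3)cc2)Oc2c(Cc3ccc(OCc4ccccc4)cc3)c(OCc3ccccc3)c(Cc3ccc(OCc4ccccc4)cc3)c(OCc3ccccc3)c12
F3 | step 4 | (2R)-flavanone (enantiomer of 8, recovered) | O=C1C[C@H](c2ccc(OCc3ccccc3)cc2)Oc2c(Cc3ccc(OCc4ccccc4)cc3)c(OCc3ccccc3)c(Cc3ccc(OCc4ccccc4)cc3)c(OCc3ccccc3)c12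
F4 | step 7 | 3,4-epoxyflavan, oxirane anti to the C2 aryl group | O1[C@H]2c3c(OCc4ccccc4)c(Cc4ccc(OCc5ccccc5)cc4)c(OCc4ccccc4)c(Cc4ccc(OCc5ccccc5)cc4)c3O[C@H](c3ccc(OCc4ccccc4)cc3)[C@H]21
F5 | step 7 | 2,3-trans-3-hydroxy-4-methoxyflavan (C4 epimers) | COC1c2c(OCc3ccccc3)c(Cc3ccc(OCc4ccccc4)cc3)c(OCc3ccccc3)c(Cc3ccc(OCc4ccccc4)cc3)c2O[C@H](c2ccc(OCc3ccccc3)cc2)[C@H]1O
F6 | step 7 | 2,3-trans-3-benzyloxy-4-methoxyflavan (C4 epimers) | COC1c2c(OCc3ccccc3)c(Cc3ccc(OCc4ccccc4)cc3)c(OCc3ccccc3)c(Cc3ccc(OCc4ccccc4)cc3)c2O[C@H](c2ccc(OCc3ccccc3)cc2)[C@H]1OCc1ccccc1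
F7 | step 7 | (2R,3S,4R) C4 epimer of 15 | O[C@@H]1c2c(OCc3ccccc3)c(Cc3ccc(OCc4ccccc4)cc3)c(OCc3ccccc3)c(Cc3ccc(OCc4ccccc4)cc3)c2O[C@H](c2ccc(OCc3ccccc3)cc2)[C@H]1OCc1ccccc1
F8 | step 8 | 3-O-TBS ether of diol 13 | O[C@H]1c2c(OCc3ccccc3)c(Cc3ccc(OCc4ccccc4)cc3)c(OCc3ccccc3)c(Cc3ccc(OCc4ccccc4)cc3)c2O[C@H](c2ccc(OCc3ccccc3)cc2)[C@H]1O[Si](C)(C)C(C)(C)C
F9 | step 8 | 3-O-TBS penta-O-benzyl dihydroflavonol | O=C1c2c(OCc3ccccc3)c(Cc3ccc(OCc4ccccc4)cc3)c(OCc3ccccc3)c(Cc3ccc(OCc4ccccc4)cc3)c2O[C@H](c2ccc(OCc3ccccc3)cc2)[C@H]1O[Si](C)(C)C(C)(C)C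
F10 | step 8 | (2R,3R)-penta-O-benzylgericudranin D (free 3-OH) | O=C1c2c(OCc3ccccc3)c(Cc3ccc(OCc4ccccc4)cc3)c(OCc3ccccc3)c(Cc3ccc(OCc4ccccc4)cc3)c2O[C@H](c2ccc(OCc3ccccc3)cc2)[C@H]1O
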